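**A small charge.** A small charge of catalyst, 0.00120 M, stood against 0.120 M of starting material in the dawn run, and my first question was whether the catalyst carried the whole rate.

the same everywhere: partner 0.132 M
- dawn: starting material 0.120 M; catalyst 0.00120 M
- dusk: starting material 0.360 M; catalyst 0.00120 M
- spring: starting material 0.120 M; catalyst 0.00120 M; target 0.0360 M
- winter: starting material 0.120 M; catalyst 0.00180 M
- midnight: starting material 0.120 M; catalyst 0.00120 M; time 10 h

| run | time / h | [target] / M |
|---|---|---|
| dawn run | 0.87 | 0.0149 |
| dawn run | 1.7 | 0.0258 |
| dawn run | 2.6 | 0.0335 |
| dawn run | 3.5 | 0.0388 |
| dawn run | 4.3 | 0.0415 |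
| dawn run | 5.2 | 0.0436 |
| dusk run | 0.87 | 0.0422 |
| dusk run | 1.7 | 0.0633 |
| dusk run | 2.6 | 0.0760 |
| dusk run | 3.5 | 0.0809 |
| dusk run | 4.3 | 0.0819 |
| dusk run | 5.2 | 0.0796 |
| spring run | 0.87 | 0.0482 |
| spring run | 1.7 | 0.0557 |
| spring run | 2.6 | 0.0606 |
| spring run | 3.5 | 0.0637 |
| spring run | 4.3 | 0.0642 |
| spring run | 5.2 | 0.0639 |
| winter run | 0.87 | 0.0196 |
| winter run | 1.7 | 0.0311 |
| winter run | 2.6 | 0.0404 |
| winter run | 3.5 | 0.0449 |
| winter run | 4.3 | 0.0474 |
| winter run | 5.2 | 0.0495 |

(scatter of a reading: 4 × 10⁻⁴ M)

- the power of [catalyst] that the first rate follows, about the charge of the dawn run; measure it at two percent of starting material made into target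
- the power of [starting material] that the first rate follows, about the charge of the dawn run; measure it at two percent of starting material made into target (one fixed amount of target, the same in the runs compared)
- target in the midnight run at 10 h, as a share of the starting material charged

- Overall: starting material + partner -> target, with catalyst as catalyst.
- Constant volume, constant temperature.
- Bound and free are read together.
- An order is taken over about fifteen percent of the charge, up and down.

**Comparing rates.** The readings start at 0.87 h, so I took the target at that first reading, the same time in each run, as my measure of the early rate, and it stood at 0.0149 M in the dawn run, 0.0196 M in the winter run and 0.0422 M in the dusk run. The dusk run held 3.00 times the starting material of the dawn run and had made 2.83 times the target, so over that wide step I took the order in starting material as 0.948.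

**Two parts.** The winter run held 1.50 times the catalyst of the dawn run, yet had made 1.32 times the target at the first reading, so I wrote the first rate as two parts: one in proportion to catalyst, and a catalyst-free one, a background reaction. In that form the relative gain in rate is the catalysed share of the dawn rate times the relative gain in catalyst, which, with the first readings standing in for the rates, put the share at 0.631. From it I got 7.02 × 10⁻⁴ M as the crossover catalyst concentration, the level at which the catalysed and catalyst-free parts are equal. In this form the order in catalyst is the catalyst level divided by that level plus the crossover, and the dawn charge, which lies above the crossover, gave 0.631.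

**The midnight flask.** The midnight run repeats the dawn charge. The dawn run had reached 36.3 % of its starting material at 5.2 h, and its last step added 0.00210 M, while the dusk readings went from 0.0819 M to 0.0796 M over the same step. I read that as a slow loss of target and kept the dawn share as my figure for 10 h.

**Forecast and result.** The forecast gave 0.7 (0.5 to 0.9) in catalyst, which it called “fractional and suggests a partly dimerised resting state”, 1 (0.8 to 1.2) in starting material and 39.5 % (36 % to 42.5 %) for the midnight run, so its catalyst order and its share stood above mine. The flask gave 0.61 in catalyst, 1.0 in starting material and 34.9 % for the midnight run.

    catalyst + partner ⇌ catalyst-reagent complex, settled at all times (1.400 M⁻¹)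
    catalyst-reagent complex + starting material → target + catalyst (572.4 M⁻¹ h⁻¹)
    target → decomposed product (0.1048 h⁻¹)
    starting material + partner → target (0.5328 M⁻¹ h⁻¹)

**The proof.** The order in catalyst of 0.61 stood beside the 0.631 reckoned from the crossover of 7.02 × 10⁻⁴ M, and it lay below one because of the conversion of starting material + partner into target, the catalyst-free part I had inferred. The dawn charge run without that step proves it: the crossover falls away there, the catalyst level divided by itself is one, and the apparent order in catalyst rose by 0.41 to 1.0.

The numbers in the tables come from a simulation from invented constants.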